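**Retrosynthetic overview**
1. The pyranone ring is made last: it is closed through its lactone C1–O2 bond on a benzoic acid whose only free ortho C–H has just been alkylated by an epihalohydrin in the same flask; loss of HBr then gives the 3-methyl enol lactone.
2. The benzylic methyl ether CH2–OMe bond comes from SN2 opening of a phthalide at its O–CH2 carbon by methoxide; the carboxyl group set free is reduced and becomes the bridging CH2.
3. The diarylmethane bond comes from a para-quinone methide of ring A captured by C5 of the phenoxide of 4-hydroxy-2-methoxybenzoic acid (ring B).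
4. Both aryl rings are the same catalogue acid; the phthalide is made from it by carboxylate-directed C–H alkylation/lactonisation with CH2Br2.
5. Ring order: rings A and B are bought; the furanone ring of the phthalide is formed and then opened; the pyranone ring is formed last.

Assumption: the target has no stereocentre or other stereogenic element (it is achiral), so the "single enantiomer" needs no stereocontrol.

**Step 1**
Reactants: 1 4-hydroxy-2-methoxybenzoic acid
Product: 3 5-hydroxy-7-methoxy-2-benzofuran-1(3H)-one, via bromomethyl acid 2 (not isolated)
Conditions: Pd(OAc)2 (10 mol %), K2HPO4 (3 equiv), CH2Br2 as solvent, 140 °C, sealed tube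
Reagents that add atoms: dibromomethane, BrCBr
Why: the potassium carboxylate directs C–H palladation to C6, the only free ortho position (C2 carries OMe), the aryl–palladium bond is alkylated by CH2Br2 and the benzylic bromide 2 is closed at once by intramolecular SN2 attack of the carboxylate, which is the known palladium-catalysed carboxylate-directed ortho-C–H alkylation/lactonisation of benzoic acids with dihaloalkanes; no stereocentre is formed.

**Step 2**
Reactants: 3 5-hydroxy-7-methoxy-2-benzofuran-1(3H)-one
Product: 4 4-hydroxy-2-methoxy-6-(methoxymethyl)benzoic acid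
Conditions: NaOMe (6 equiv), MeOH, 150 °C, sealed vessel; then cold 1 M HCl
Reagents that add atoms: sodium methoxide, [Na+].[O-]C
Why: addition of methoxide to the lactone carbonyl is reversible and unproductive, whereas SN2 attack at the benzylic O–CH2 carbon (alkyl–oxygen cleavage of the lactone) expels the carboxylate irreversibly and forms the CH2–OMe bond, as in the classical opening of phthalide by alkoxides and phenoxides to 2-(alkoxymethyl)benzoates; no stereocentre is formed.

**Step 3**
Reactants: 4 4-hydroxy-2-methoxy-6-(methoxymethyl)benzoic acid; 1 4-hydroxy-2-methoxybenzoic acid (3 equiv, excess recovered)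
Product: 7 4-hydroxy-5-{[4-hydroxy-2-methoxy-6-(methoxymethyl)phenyl]methyl}-2-methoxybenzoic acid, via benzyl alcohol 5 (not isolated), via quinone methide 6 (not isolated)
Conditions: BH3·THF (4 equiv), THF, 0 °C to 40 °C; MeOH quench, evaporate; then 1 (3 equiv), 2 M aq NaOH, 1,4-dioxane, 70 °C; cold HCl work-up
Reagents that add atoms: none
Why: borane reduces the free carboxylic acid through its acyloxyborane without touching the ethers, and in hot aqueous NaOH the para-hydroxybenzyl alcohol 5 loses hydroxide from its phenoxide to give quinone methide 6, which is captured by C5 of the dianion of 1 (ortho to O−, para to OMe, the only unhindered activated carbon) in a phenoxide C-alkylation (quinone methide 1,6-addition, Lederer–Manasse type); no stereocentre is formed.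

**Step 4**
Reactants: 7 4-hydroxy-5-{[4-hydroxy-2-methoxy-6-(methoxymethyl)phenyl]methyl}-2-methoxybenzoic acid; 8 2-(bromomethyl)oxirane (racemic epibromohydrin, 1.5 equiv)
Product: 11 6-hydroxy-5-{[4-hydroxy-2-methoxy-6-(methoxymethyl)phenyl]methyl}-8-methoxy-3-methyl-1H-isochromen-1-one, via bromomethyl lactone 9 (not isolated), via exo-methylene lactone 10 (not isolated)
Conditions: Pd(OAc)2 (5 mol %), N-acetylglycine (10 mol %), KOAc (1.5 equiv), (CF3)2CHOH, 60 °C; strip solvent and excess 8 in vacuo; then DBU (6 equiv), toluene, 100 °C
Reagents that add atoms: none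
Why: Proposed new method: a one-flask formal [4+2] annulation in which the epihalohydrin acts as a propyne equivalent at the right oxidation level, by carboxylate-directed palladation (divalent palladium with an amino acid ligand) at C6 of 7, SN2-type opening of the epoxide at its CH2 terminus by the aryl–palladium bond, lactonisation of the resulting bromohydrin acid (the ring-closing C1–O2 bond) to 9, then E2 loss of HBr with DBU to exocyclic enol lactone 10 and base-mediated 1,3-hydrogen shift to the conjugated 3-methylisocoumarin 11; the closest known reactions are the palladium-catalysed ortho-C–H alkylation of benzoic acids with epoxides to 3,4-dihydroisocoumarins and the DBU dehydrohalogenation of 3-(halomethyl)-3,4-dihydroisocoumarins, which have not been joined into an annulation nor run on a flanked C–H of a free-phenol acid; C3 of 9 forms racemic and the centre is destroyed in 10 and 11.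

**Compound list**
1 | 4-hydroxy-2-methoxybenzoic acid | COc1cc(O)ccc1C(=O)O | starting material
2 | 2-(bromomethyl)-4-hydroxy-6-methoxybenzoic acid | COc1cc(O)cc(CBr)c1C(=O)O | intermediate
3 | 5-hydroxy-7-methoxy-2-benzofuran-1(3H)-one | COc1cc(O)cc2c1C(=O)OC2 | intermediate
4 | 4-hydroxy-2-methoxy-6-(methoxymethyl)benzoic acid | COCc1cc(O)cc(OC)c1C(=O)O | intermediate
5 | 4-(hydroxymethyl)-3-methoxy-5-(methoxymethyl)phenol | COCc1cc(O)cc(OC)c1CO | intermediate
6 | 3-methoxy-5-(methoxymethyl)-4-methylidenecyclohexa-2,5-dien-1-one | C=C1C(COC)=CC(=O)C=C1OC | intermediate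
7 | 4-hydroxy-5-{[4-hydroxy-2-methoxy-6-(methoxymethyl)phenyl]methyl}-2-methoxybenzoic acid | COCc1cc(O)cc(OC)c1Cc1cc(C(=O)O)c(OC)cc1O | intermediate
8 | 2-(bromomethyl)oxirane (racemic) | BrCC1CO1 | starting material
9 | 3-(bromomethyl)-6-hydroxy-5-{[4-hydroxy-2-methoxy-6-(methoxymethyl)phenyl]methyl}-8-methoxy-3,4-dihydro-1H-isochromen-1-one (racemic) | COCc1cc(O)cc(OC)c1Cc1c(O)cc(OC)c2c1CC(CBr)OC2=O | intermediate
10 | 6-hydroxy-5-{[4-hydroxy-2-methoxy-6-(methoxymethyl)phenyl]methyl}-8-methoxy-3-methylidene-3,4-dihydro-1H-isochromen-1-one | COCc1cc(O)cc(OC)c1Cc1c(O)cc(OC)c2c1CC(=C)OC2=O | intermediate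
11 | 6-hydroxy-5-{[4-hydroxy-2-methoxy-6-(methoxymethyl)phenyl]methyl}-8-methoxy-3-methyl-1H-isochromen-1-one | COCc1cc(O)cc(OC)c1Cc1c(O)cc(OC)c2c(=O)oc(C)cc12 | target

**Step count and risks**
Total steps: 4. Longest linear sequence: 4 (1 → 3 → 4 → 7 → 11).

The three steps most likely to fail:

Step 1. The free phenol of 1 may be O-alkylated by CH2Br2 under phosphate at 140 °C, and the electron-rich ortho-methoxy acid may protodecarboxylate on palladium. The fallback masks the phenol, which also makes the ring less electron-rich. It sets out from 1: pivaloyl chloride in aqueous NaOH at 0 °C gives 2-methoxy-4-(pivaloyloxy)benzoic acid F1. The same Pd(OAc)2/K2HPO4/CH2Br2 conditions then give 7-methoxy-1-oxo-1,3-dihydro-2-benzofuran-5-yl 2,2-dimethylpropanoate F2. F2 is put directly into the step 2 conditions, where NaOMe removes the pivaloyl group and opens the lactone, so the fallback comes back to the route at 4.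

Step 3. Reduction of the hindered, electron-rich acid 4 may be slow or may over-reduce the benzylic position to a methyl group. Any hydride left over would also reduce quinone methide 6. The fallback replaces the one-flask borane sequence on the free acid by a stepwise ester route with a nucleophilic hydride. It sets out from 4: trimethylsilyldiazomethane in MeOH–toluene at 0 °C esterifies only the carboxyl group to methyl 4-hydroxy-2-methoxy-6-(methoxymethyl)benzoate F3. LiAlH4 in THF at 0 °C reduces F3 to 5, which is now isolated by a neutral work-up so that no hydride is carried forward. 5 is then condensed with 1 (3 equiv) in 2 M aqueous NaOH at 70 °C as before, and the fallback comes back to the route at 7.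

Step 4 (the proposed new step). Palladation must occur at a C–H flanked by the carboxylate and the benzyl group. The electron-rich ring A may be alkylated by the epoxide in the fluorinated alcohol. In the DBU stage the phenoxides may be O-alkylated by the bromomethyl lactone or by traces of 8. The fallback uses known chemistry with a different three-carbon partner and no base stage. It sets out from 7: trimethylsulfoxonium iodide and KOtBu in refluxing THF give dimethylsulfoxonium methylide F4, and two equivalents of F4 with acetyl chloride at 0 °C give 1-(dimethyl(oxo)-λ6-sulfanylidene)propan-2-one F5. Acid 7 and F5 with [RuCl2(p-cymene)]2 (5 mol %) and NaOAc in CF3CH2OH at 90 °C undergo the known carboxylate-directed, redox-neutral C–H acylmethylation (divalent ruthenium, carbene transfer from the ylide). This gives 4-hydroxy-5-{[4-hydroxy-2-methoxy-6-(methoxymethyl)phenyl]methyl}-2-methoxy-6-(2-oxopropyl)benzoic acid F6, which cyclodehydrates in the same flask (enol lactonisation), so the fallback comes back to the route at 11.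

**Further compounds**
F1 | step 1 | 2-methoxy-4-(pivaloyloxy)benzoic acid | COc1cc(OC(=O)C(C)(C)C)ccc1C(=O)O
F2 | step 1 | 7-methoxy-1-oxo-1,3-dihydro-2-benzofuran-5-yl 2,2-dimethylpropanoate | COc1cc(OC(=O)C(C)(C)C)cc2c1C(=O)OC2
F3 | step 3 | methyl 4-hydroxy-2-methoxy-6-(methoxymethyl)benzoate | COCc1cc(O)cc(OC)c1C(=O)OC
F4 | step 4 | dimethylsulfoxonium methylide | C=S(C)(C)=O
F5 | step 4 | 1-(dimethyl(oxo)-λ6-sulfanylidene)propan-2-one | CC(=O)C=S(C)(C)=O
F6 | step 4 | 4-hydroxy-5-{[4-hydroxy-2-methoxy-6-(methoxymethyl)phenyl]methyl}-2-methoxy-6-(2-oxopropyl)benzoic acid | COCc1cc(O)cc(OC)c1Cc1c(O)cc(OC)c(C(=O)O)c1CC(C)=O
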